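The data were generated by integration from invented constants.

The vessel is stirred at constant volume with the gas held at 44 mM, and I follow the 0.10 M of starting complex through its exchanges, so I write every amount as a fraction of its charge.

common to all: gas 44 mM (held)

| flask | starting complex | leaving ligand | remark | time |
|---|---|---|---|---|
| autumn | 0.10 M (in portions, 4) | 0.34 M | run made earlier; portions every 4.0 min |  |
| dusk | 0.10 M (in portions, 4) | 0.75 M | run made earlier; portions every 4.0 min |  |
| noon | 0.20 M (in portions, 4) | 0.50 M | run made earlier; portions every 4.0 min |  |
| Sunday's | 0.10 M (in portions, 4) | 0.500 M | the portions of starting complex follow each other after 4.0 min, the first at the start | 8.0 h |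
| Saturday's | 0.10 M (in portions, 4) | 0.500 M | the portions of starting complex follow each other after 4.0 min, the first at the start | 25 h |

| run | time / h | complex with three exchanged / % | starting complex / % | complex with two exchanged / % | complex with one exchanged / % |
|---|---|---|---|---|---|
| autumn | 1.33 | 2 | 86 | 1 | 15 |
| autumn | 2.50 | 0 | 75 | 2 | 17 |
| autumn | 4.00 | 0 | 58 | 9 | 26 |
| autumn | 5.00 | 4 | 50 | 13 | 26 |
| dusk | 0.667 | 0 | 97 | 0 | 4 |
| dusk | 1.50 | 4 | 80 | 1 | 12 |
| dusk | 3.00 | 1 | 70 | 5 | 17 |
| dusk | 5.00 | 2 | 53 | 13 | 22 |
| noon | 1.33 | 2 | 82 | 0 | 8 |
| noon | 2.50 | 2 | 73 | 0 | 12 |
| noon | 4.00 | 0 | 64 | 3 | 21 |
| noon | 5.00 | 4 | 59 | 6 | 25 |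

(standard deviation of a reading: 2 percentage points)

- at the start none of the gas is in solution
- a reading or a percentage of complex with one exchanged counts all its forms, free or not
- a reading of starting complex is of its free form alone

* which of these there is most of at the end, counted by the starting complex in it, Sunday's (starting complex / complex with two exchanged / complex with three exchanged / complex with one exchanged)
* which of these there is most of at the end, counted by the starting complex in it, Saturday's (starting complex / complex with two exchanged / complex with three exchanged / complex with one exchanged)
* amount of the one of these that there is most of at the end, in percent of the starting complex charged, Sunday's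
* amount of the one of these that there is most of at the end, in percent of the starting complex charged, Saturday's

First I ask which settings must be known well. The portions end after 0.200 h, hardly any of Sunday's time, so their spacing can be rough. Moving the leaving ligand from 0.34 M to 0.75 M shifts the free starting complex at 5.00 h by 3 percentage points, against a scatter of 2 points, so it can be rough too. The gas was 44 mM, 44 mM and 44 mM in those runs, which gives no test of it. The charge matters: at 0.20 M the noon run shows less complex with two exchanged at 5.00 h, 6%, than the autumn and dusk runs, with 13% and 13% at leaving ligand on either side of noon's 0.50 M.

The balance of the charge shows why I look there. Free starting complex is read alone, but complex with one exchanged is read with its bound forms, so the readings fall short of the whole. I take that gap as the idle adduct, which holds one of each. At 5.00 h, autumn and dusk average a gap of 0.0850, with free starting complex 0.515 and free complex with one exchanged 0.155. The binding number, the gap divided by the product of those two free fractions, is 1.06, a reading with wide scatter. For a fixed binding equilibrium it scales with the charge.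

For Sunday's I continue the first-order fall of the free starting complex to 0.346. Holding the free complex with one exchanged at 0.155, the gap is 0.0571. The balance leaves 0.385 for the two later complexes together, so I expect starting complex to lead narrowly.

The forecast gives starting complex at 42% for Sunday's, above my figure, and complex with three exchanged at 60% for Saturday's, with the remark “The third step is poorly defined”.

Sunday's flask gives starting complex at 41.7%, and Saturday's gives complex with two exchanged at 50.3%.

    incoming ligand → decomposed reagent (k = 1.00 × 10⁻⁴ /s)
    complex with one exchanged + incoming ligand ⇌ leaving ligand + complex with two exchanged (K = 180, k = 0.00720 /M/s)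
    complex with two exchanged + incoming ligand ⇌ leaving ligand + complex with three exchanged (K = 15.0, k = 0.00810 /M/s)
    starting complex + complex with one exchanged ⇌ idle adduct, settled at all times (K = 8.70 /M)
    starting complex + incoming ligand ⇌ leaving ligand + complex with one exchanged (K = 29.0, k = 0.00300 /M/s)
    gas ⇌ incoming ligand, rate k6*(csat - [incoming ligand]) (kL = 1.70 × 10⁻⁴ /s)

On Sunday's, complex with two exchanged is still made 3.10 times faster than it is used up. With Sunday's end fractions, the binding number gives a gap of 0.0704, and the idle adduct stands at 0.0576 as pairs. In the neighbour flask, Sunday's with 0.025 M of starting complex, the number scales to 0.266 and gives 0.0110, against 0.00900 found there, where complex with two exchanged leads at 34.7%.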